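**Retrosynthetic overview**
1. Cut the CH2–aryl bond of the dihydrochalcone: the ring A ketone reacts as its homoenolate (β-carbanion), stored as a 1-arylcyclopropanol, and is joined to 4-bromophenol by palladium-catalysed ring-opening arylation (last step, no protecting groups).
2. The 1-arylcyclopropanol comes from the ring A methyl ester (Kulinkovich cyclopropanation).
3. The pyran ring comes from a 3-prenyl resorcylate and prenal (condensation, then oxa-6π electrocyclisation at C5, the only free nucleophilic carbon).
4. The 3-prenyl resorcylate comes from methyl 2,4-dihydroxybenzoate and prenyl bromide (ortho-C-prenylation).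
5. Ring order: rings A and B are bought; the pyran ring is formed in step 2; a cyclopropane is built in step 3 and opened in step 4.

Assumption: the target has no stereocentre and no stereogenic double bond (it is achiral), so the route delivers the one compound the SMILES describes and needs no stereocontrol.

**Step 1**
Reactants: 1 methyl 2,4-dihydroxybenzoate; 2 prenyl bromide (1-bromo-3-methylbut-2-ene)
Product: 3 methyl 2,4-dihydroxy-3-(3-methylbut-2-en-1-yl)benzoate
Conditions: NaH (1.1 equiv), toluene, 0 °C to rt; then 2 (1.0 equiv), rt to 50 °C, 16 h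
Reagents that add atoms: none
Why: Ortho-C-prenylation of a phenoxide (C-alkylation of the tight sodium phenoxide ion pair in a non-polar solvent): only the non-chelated 4-OH is deprotonated and the carbon between the two oxygens (C3) is the most nucleophilic ortho position, so the prenyl group enters there, the minor 5-prenyl and O-prenyl isomers being removed by chromatography; no stereocentre is formed.

**Step 2**
Reactants: 3 methyl 2,4-dihydroxy-3-(3-methylbut-2-en-1-yl)benzoate; 4 3-methylbut-2-enal (prenal)
Product: 6 methyl 7-hydroxy-2,2-dimethyl-8-(3-methylbut-2-en-1-yl)-2H-chromene-6-carboxylate, via ortho-quinone methide 5 (not isolated)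
Conditions: 4 (2.0 equiv), ethylenediammonium diacetate (20 mol%), xylene, 140 °C, 10 h
Reagents that add atoms: none
Why: Amine-salt-catalysed Knoevenagel-type condensation of the phenol with the enal followed by oxa-6π electrocyclisation: with C1 and C3 substituted, C5 (ortho to the free 4-OH) is the only open nucleophilic carbon, so dehydration gives ortho-quinone methide 5, which closes to the linear 2,2-dimethyl-2H-chromene; the quaternary carbon carries two methyl groups and is not a stereocentre.

**Step 3**
Reactants: 6 methyl 7-hydroxy-2,2-dimethyl-8-(3-methylbut-2-en-1-yl)-2H-chromene-6-carboxylate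
Product: 7 6-(1-hydroxycyclopropyl)-2,2-dimethyl-8-(3-methylbut-2-en-1-yl)-2H-chromen-7-ol
Conditions: Ti(OiPr)4 (1.2 equiv), EtMgBr (3.6 equiv, added over 2 h), THF, 0 °C to rt; then H2O
Reagents that add atoms: ethylmagnesium bromide (EtMgBr), CC[Mg]Br
Why: Kulinkovich cyclopropanation: one equivalent of EtMgBr takes the phenol proton, and the diisopropoxytitanacyclopropane made from EtMgBr and Ti(OiPr)4 adds twice to the ester carbonyl as a 1,2-dicarbanion to give the 1-arylcyclopropanol, while the trisubstituted prenyl alkene and the cyclic cis alkene do not exchange onto titanium.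

**Step 4**
Reactants: 7 6-(1-hydroxycyclopropyl)-2,2-dimethyl-8-(3-methylbut-2-en-1-yl)-2H-chromen-7-ol; 8 4-bromophenol
Product: 10 1-[7-hydroxy-2,2-dimethyl-8-(3-methylbut-2-en-1-yl)-2H-chromen-6-yl]-3-(4-hydroxyphenyl)propan-1-one (target), via palladium homoenolate Pd(XPhos)(4-HOC6H4)(CH2CH2COAr) 9 (not isolated)
Conditions: Pd(OAc)2 (10 mol%), XPhos (20 mol%), Cs2CO3 (3.0 equiv), 8 (1.5 equiv), degassed toluene/THF 4:1, 80 °C, 12 h
Reagents that add atoms: none
Why: Palladium-catalysed ring-opening cross-coupling of a cyclopropanol with an aryl bromide: oxidative addition of 8 to zerovalent palladium, exchange to the palladium cyclopropanolate and strain-driven β-carbon elimination give the divalent palladium homoenolate 9, whose nucleophilic ketone β-carbon reductively eliminates onto the aryl group faster than β-hydride elimination under the bulky XPhos ligand, forming the CH2–aryl bond and the chelated ortho-hydroxy ketone in one operation with both phenols left free (an untested extension of the known coupling); no stereocentre is formed.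

**Compound list**
1 | methyl 2,4-dihydroxybenzoate | COC(=O)c1ccc(O)cc1O | starting material
2 | prenyl bromide (1-bromo-3-methylbut-2-ene) | CC(C)=CCBr | starting material
3 | methyl 2,4-dihydroxy-3-(3-methylbut-2-en-1-yl)benzoate | COC(=O)c1ccc(O)c(CC=C(C)C)c1O | intermediate
4 | 3-methylbut-2-enal (prenal) | CC(C)=CC=O | starting material
5 | ortho-quinone methide, methyl (3Z)-6-hydroxy-5-(3-methylbut-2-en-1-yl)-3-(3-methylbut-2-en-1-ylidene)-4-oxocyclohexa-1,5-diene-1-carboxylate (not isolated) | COC(=O)C1=C/C(=C/C=C(C)C)C(=O)C(CC=C(C)C)=C1O | intermediate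
6 | methyl 7-hydroxy-2,2-dimethyl-8-(3-methylbut-2-en-1-yl)-2H-chromene-6-carboxylate | COC(=O)c1cc2C=CC(C)(C)Oc2c(CC=C(C)C)c1O | intermediate
7 | 6-(1-hydroxycyclopropyl)-2,2-dimethyl-8-(3-methylbut-2-en-1-yl)-2H-chromen-7-ol | CC(C)=CCc1c(O)c(C2(O)CC2)cc2C=CC(C)(C)Oc12 | intermediate
8 | 4-bromophenol | Oc1ccc(Br)cc1 | starting material
9 | palladium homoenolate Pd(XPhos)(4-HOC6H4)(CH2CH2COAr), Ar = the ring A chromenyl group of 10; divalent palladium; XPhos left out of the SMILES (not isolated) | CC(C)=CCc1c(O)c(C(=O)CC[Pd]c2ccc(O)cc2)cc2c1OC(C)(C)C=C2 | intermediate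
10 | 1-[7-hydroxy-2,2-dimethyl-8-(3-methylbut-2-en-1-yl)-2H-chromen-6-yl]-3-(4-hydroxyphenyl)propan-1-one (CNP0163015.0) | CC(C)=CCc1c(O)c(C(=O)CCc2ccc(O)cc2)cc2c1OC(C)(C)C=C2 | target

**Step count and risks**
Total step count: 4. Longest linear sequence: 4 steps (1 to 3 to 6 to 7 to 10).

The three steps most likely to fail, most risky first:

Step 4 (key coupling). The cesium phenoxides may bind palladium or make 8 a sluggish electrophile. The homoenolate may also be protonated to the ethyl ketone, or undergo β-hydride elimination to an enone that would close to a chromanone. The fallback masks both phenols, so the coupling runs on a plain 1-arylcyclopropanol and a neutral aryl bromide, which is the closest situation to precedent. It sets out from 7. Phenol-selective silylation (TBSCl, imidazole, DMF, rt; the tertiary cyclopropanol is not silylated) gives 1-[7-[(tert-butyldimethylsilyl)oxy]-2,2-dimethyl-8-(3-methylbut-2-en-1-yl)-2H-chromen-6-yl]cyclopropan-1-ol F4. Coupling of F4 with commercial (4-bromophenoxy)(tert-butyl)dimethylsilane under Pd(OAc)2/XPhos/Cs2CO3 in toluene at 80 °C gives 1-[7-[(tert-butyldimethylsilyl)oxy]-2,2-dimethyl-8-(3-methylbut-2-en-1-yl)-2H-chromen-6-yl]-3-[4-[(tert-butyldimethylsilyl)oxy]phenyl]propan-1-one F5. Treatment with TBAF/AcOH in THF at 0 °C removes both silyl groups, and the fallback comes back to the route at 10.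

Step 3 (Kulinkovich reaction on the free, chelated phenol). The magnesium or titanium aryloxide may deactivate the ester or tie up the titanium reagent. The fallback sets out from 6. Silylation of the phenol (TBSOTf, 2,6-lutidine, CH2Cl2, 0 °C) gives methyl 7-[(tert-butyldimethylsilyl)oxy]-2,2-dimethyl-8-(3-methylbut-2-en-1-yl)-2H-chromene-6-carboxylate F3. The Kulinkovich reaction on this non-acidic ester (EtMgBr 2.6 equiv, Ti(OiPr)4 1.0 equiv, THF, 0 °C to rt) gives 1-[7-[(tert-butyldimethylsilyl)oxy]-2,2-dimethyl-8-(3-methylbut-2-en-1-yl)-2H-chromen-6-yl]cyclopropan-1-ol F4. Fluoride cleavage (TBAF/AcOH, THF, 0 °C) then comes back to the route at 7. The same end point is reached if the silyl group has migrated to the cyclopropanol oxygen.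

Step 1 (regioselectivity and yield of the direct C-prenylation). The fallback replaces it by an ether formation and aromatic Claisen rearrangement sequence. It sets out from 1. Alkylation of the free 4-OH with 3-chloro-3-methylbut-1-yne (K2CO3, KI, CuI cat., acetone, reflux) gives methyl 2-hydroxy-4-[(2-methylbut-3-yn-2-yl)oxy]benzoate F1. Semihydrogenation (H2, Pd/CaCO3 poisoned with Pb(OAc)2, quinoline, EtOAc) gives methyl 2-hydroxy-4-[(2-methylbut-3-en-2-yl)oxy]benzoate F2. Heating in N,N-diethylaniline at 130 °C brings about the Claisen rearrangement to C3, directed by bond fixation in the chelated ring, and delivers the normal prenyl group. The fallback comes back to the route at 3.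

**Further compounds**
F1 | step 1 | methyl 2-hydroxy-4-[(2-methylbut-3-yn-2-yl)oxy]benzoate | COC(=O)c1ccc(OC(C)(C)C#C)cc1O
F2 | step 1 | methyl 2-hydroxy-4-[(2-methylbut-3-en-2-yl)oxy]benzoate | COC(=O)c1ccc(OC(C)(C)C=C)cc1O
F3 | step 3 | methyl 7-[(tert-butyldimethylsilyl)oxy]-2,2-dimethyl-8-(3-methylbut-2-en-1-yl)-2H-chromene-6-carboxylate | COC(=O)c1cc2C=CC(C)(C)Oc2c(CC=C(C)C)c1O[Si](C)(C)C(C)(C)C
F4 | step 3 | 1-[7-[(tert-butyldimethylsilyl)oxy]-2,2-dimethyl-8-(3-methylbut-2-en-1-yl)-2H-chromen-6-yl]cyclopropan-1-ol | CC(C)=CCc1c(O[Si](C)(C)C(C)(C)C)c(C2(O)CC2)cc2C=CC(C)(C)Oc12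
F5 | step 4 | 1-[7-[(tert-butyldimethylsilyl)oxy]-2,2-dimethyl-8-(3-methylbut-2-en-1-yl)-2H-chromen-6-yl]-3-[4-[(tert-butyldimethylsilyl)oxy]phenyl]propan-1-one | CC(C)=CCc1c(O[Si](C)(C)C(C)(C)C)c(C(=O)CCc2ccc(O[Si](C)(C)C(C)(C)C)cc2)cc2c1OC(C)(C)C=C2
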